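The constants below do not weigh alike, so before I reckon I ask which of them I have to know well. Initiator starts chains, free monomer adds to living ends and returns from them, and living ends die in pairs.

all flasks: initiator 100 mM; time 3.0 min
- north-west: free monomer 1.0 M
- south-east: free monomer 2.0 M

    free monomer + initiator → living end + monomer in chains (k1 = 0.295 M⁻¹ s⁻¹)
    free monomer + living end → monomer in chains + living end, rate k2*[living end]*[free monomer] (k2 = 0.0939 M⁻¹ s⁻¹)
    monomer in chains + living end → free monomer + living end, rate k3*[living end] as long as [monomer in chains] is above zero (k3 = 0.0311 s⁻¹)
    2 living end → dead end (k4 = 0.0586 M⁻¹ s⁻¹)

* which of the two ends with the longer chains by the average number of monomer units in a chain (chains begun, living or dead) ("neither" if they lie within 10 %) (north-west / south-east / neither)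
* average number of monomer units in a chain (chains begun, living or dead) at the end, north-west
* average number of monomer units in a chain (chains begun, living or dead) at the end, south-east

- two of one species on the left: rate k times its square, two consumed each time
- the average divides the monomer in chains by the number of chains begun, living and dead together
- run time (north-west): 3.0 min

The initiation constant 0.295 M⁻¹ s⁻¹ gives initiator a time constant of 3.39 s in north-west, far shorter than the run of 3.0 min. So I need it roughly, and I take chains begun as the charge 100 mM. The constants 0.0939 M⁻¹ s⁻¹ and 0.0311 s⁻¹ must be known well. Addition runs at 0.0939 M⁻¹ s⁻¹ times c(living end) times c(free monomer), return at 0.0311 s⁻¹ times c(living end), so the living end cancels from their ratio. That ratio is c(free monomer) over 0.331 M, the balance level (the equilibrium monomer concentration).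

As free monomer falls, the ratio drifts toward 1, and the gap to the balance level closes with a time constant that lengthens as c(living end) falls. The termination constant 0.0586 M⁻¹ s⁻¹ enters here: c(living end) falls from 100 mM on a scale of 85.3 s. Taking every chain as begun at the start and integrating, I estimate that the gap shrinks by the factor (1 + t/85.3 s) to the power −0.801, which is 0.403 for either flask, as both hold the same initiator. Each chain begun takes one free monomer, so free monomer starts from its charge less 100 mM, and the gap opens at that amount less the balance level. Dividing what has left free monomer by 100 mM gives 4.40 in north-west and 10.4 in south-east, so I expect south-east.

The forecast says south-east, with 4.4 and 10.4, its grounds being “Propagation and depropagation relax free monomer toward” the same level.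

The simulation gives south-east, with 4.40 in north-west and 10.4 in south-east. In north-west at 3.00 min, monomer in chains is made 1.69 times as fast as it is used up, down from 2.15 at 0.962 min. That is c(free monomer) of 0.560 M over the balance level 0.331 M. The forecast's 4.4 stops holding in a north-west copy with 0.060 M of initiator: the balance level stays, the factor becomes 0.519, I reckon 5.88, and that flask gives 5.87.

(The numbers were set for the occasion, and the outcome is calculated.)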